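**Plan**
1.  Retrosynthetic cuts: the acetate and the diol ethers; C8=C17 (Wittig); the C3 carbonyl helper (Wolff–Kishner); C1–C10 of ring A (6-endo radical closure of a C10 radical onto a C3 vinyl ketone); C8–C9 of ring B (carbonyl-ene); C4–C5 (Ireland–Claisen); C9–C10/C9–C11 (carbonylative Suzuki–Miyaura, C9 from CO); C13–C14 (crotylboration).
2.  Forward order: side chain C11–C15 and a C5–C8/C10/C20 alkenyl iodide are joined through CO to an open-chain enone; reduction, acylation and a [3,3] shift put the C4 gem-dimethyl arm on C5; ring B closes, then ring A; C3 is cleared, C8 is methylenated, the 15-acetate is set.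
3.  Stereochemistry: C13/C14 come from a reagent-controlled syn-crotylboration; the C9 carbinol is set by oxazaborolidine catalysis and transferred suprafacially to C5 in the Claisen chair; C5 then sets C9 (ene chair) and C10 (radical closure) by substrate control.
4.  Enabling feature: C10 is the methyl-bearing quaternary carbon of ring B between C5 and C9, so it can be carried as an exocyclic C10=CH2 that takes up a hydrogen atom to give the tertiary radical together with its methyl (C20). C1 ends the arm C4(Me2)–C3–C2 on C5, where a temporary C3 carbonyl makes C1=C2 a radical acceptor placed for 6-endo closure of ring A.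

Key step: step 14

Remark: atoms carry labdane numbers throughout; the C8 carbinol of 22–26 is a temporary stereocenter, drawn as expected from the closed ene transition state, and it disappears in step 16.

**Step 1**
Reactants: 1 2-[(4-methoxybenzyl)oxy]acetaldehyde; 2 (Z)-but-2-ene
Product: 5 (2S,3R)-1-[(4-methoxybenzyl)oxy]-3-methylpent-4-en-2-ol, via (Z)-crotylbis(isopinocampheyl)borane 3 (not isolated), via O-boryl adduct 4 (not isolated)
Conditions: 2, KOtBu, n-BuLi, THF, −78 to −45 °C; (−)-Ipc2BOMe [from (+)-α-pinene], −78 °C; BF3·OEt2; 1, −78 °C; then NaOH, H2O2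
Reagents that add atoms: none
Why: Brown crotylboration through a closed chair transition state, in which the Z crotyl geometry should give the syn C13/C14 pair and the isopinocampheyl groups select the aldehyde face leading to 14S (hence 13R).

**Step 2**
Reactants: 5
Product: 6 (2S,3R)-1,2-bis[(4-methoxybenzyl)oxy]-3-methylpent-4-ene
Conditions: NaH, PMBCl, Bu4NI (cat.), DMF, 0 °C to rt
Reagents that add atoms: 4-methoxybenzyl chloride, COc1ccc(CCl)cc1
Why: Williamson etherification of the secondary alkoxide touches no stereocenter and gives both oxygens the same oxidatively removable group, which should survive bases, hydrides, Lewis acids and hot KOH.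

**Step 3**
Reactants: 7 hex-4-yn-1-ol
Product: 8 tert-butyl(hex-4-yn-1-yloxy)dimethylsilane
Conditions: TBSCl, imidazole, CH2Cl2, rt
Reagents that add atoms: tert-butyldimethylsilyl chloride, CC(C)(C)[Si](C)(C)Cl
Why: Standard silylation of a primary alcohol masks the future C8 oxygen.

**Step 4**
Reactants: 8
Product: 10 (E)-tert-butyl[(5-iodohex-4-en-1-yl)oxy]dimethylsilane, via alkenylzirconocene chloride 9 (not isolated)
Conditions: Cp2Zr(H)Cl (1.8 equiv), THF, rt to 40 °C; then I2, 0 °C
Reagents that add atoms: iodine, II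
Why: Hydrozirconation is a syn addition and excess Cp2Zr(H)Cl should equilibrate the metal to the less hindered methyl-bearing alkyne carbon, so iodinolysis with retention gives the E 2-iodoalkene (C10 with its C20 methyl, C5 to C8).

**Step 5**
Reactants: 6; 10
Product: 12 (4E,9R,10S)-1-[(tert-butyldimethylsilyl)oxy]-10,11-bis[(4-methoxybenzyl)oxy]-5,9-dimethylundec-4-en-6-one, via B-alkyl-9-BBN 11 (not isolated)
Conditions: 6, 9-BBN-H, THF, rt; then 10, CO (1 atm), Pd(PPh3)4 (5 mol%), K3PO4, dioxane, 50 °C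
Reagents that add atoms: carbon monoxide, [C-]#[O+]
Why: Carbonylative B-alkyl Suzuki–Miyaura coupling, in which anti-Markovnikov hydroboration puts boron on C11, the alkenyl iodide adds to zerovalent palladium with retention of the E geometry and CO inserts before transmetalation, so the carbonyl carbon becomes C9.

**Step 6**
Reactants: 12
Product: 13 (4E,6S,9R,10S)-1-[(tert-butyldimethylsilyl)oxy]-10,11-bis[(4-methoxybenzyl)oxy]-5,9-dimethylundec-4-en-6-ol
Conditions: (R)-Me-CBS oxazaborolidine (C18H20BNO, 10 mol%), catecholborane, toluene, −78 °C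
Reagents that add atoms: none
Why: Corey–Bakshi–Shibata reduction, in which the α-methylalkenyl group acts as the large and the CH2 chain as the small substituent, so the (R)-catalyst should deliver hydride to the face that gives the 6S carbinol (C9).

**Step 7**
Reactants: 13
Product: 14 (4E,6S,9R,10S)-1-[(tert-butyldimethylsilyl)oxy]-10,11-bis[(4-methoxybenzyl)oxy]-5,9-dimethylundec-4-en-6-yl 2-methylpropanoate
Conditions: i-PrCOCl, pyridine, DMAP (cat.), CH2Cl2, 0 °C to rt
Reagents that add atoms: isobutyryl chloride, CC(C)C(Cl)=O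
Why: O-Acylation with retention at C9 attaches the unit that becomes C3, C4 and both C4 methyl groups.

**Step 8**
Reactants: 14
Product: 17 (3R,4E,8R,9S)-3-{3-[(tert-butyldimethylsilyl)oxy]propyl}-9,10-bis[(4-methoxybenzyl)oxy]-2,2,4,8-tetramethyldec-4-enoic acid, via silyl ketene acetal 15 (not isolated), via trimethylsilyl ester 16 (not isolated)
Conditions: LDA, THF, −78 °C; TMSCl, Et3N, −78 °C to rt, then 60 °C; aqueous citric acid work-up
Reagents that add atoms: none
Why: Ireland–Claisen rearrangement through a chair with the C9 substituent equatorial, so the C9–O stereocenter is transferred suprafacially across the E olefin to C5 (3R in 17) and the new C9=C10 olefin forms E; the symmetric dimethylketene acetal makes enolate geometry irrelevant.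

**Step 9**
Reactants: 17
Product: 19 (3R,4E,8R,9S)-3-{3-[(tert-butyldimethylsilyl)oxy]propyl}-N-methoxy-9,10-bis[(4-methoxybenzyl)oxy]-N,2,2,4,8-pentamethyldec-4-enamide, via acid chloride 18 (not isolated)
Conditions: 1-chloro-N,N,2-trimethylprop-1-en-1-amine, CH2Cl2, 0 °C; then MeNHOMe·HCl, Et3N, 0 °C to rt
Reagents that add atoms: N,O-dimethylhydroxylamine hydrochloride, CNOC.Cl
Why: Neutral acid chloride formation (Ghosez reagent) spares the silyl ether and activates the hindered α-quaternary acid for Weinreb amide formation.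

**Step 10**
Reactants: 19
Product: 20 (3R,4E,8R,9S)-3-(3-hydroxypropyl)-N-methoxy-9,10-bis[(4-methoxybenzyl)oxy]-N,2,2,4,8-pentamethyldec-4-enamide
Conditions: Bu4NF, THF, 0 °C to rt
Reagents that add atoms: none
Why: Fluoride cleaves the primary silyl ether only, since the PMB ethers and the amide are inert to it.

**Step 11**
Reactants: 20
Product: 21 (3R,4E,8R,9S)-N-methoxy-9,10-bis[(4-methoxybenzyl)oxy]-N,2,2,4,8-pentamethyl-3-(3-oxopropyl)dec-4-enamide
Conditions: Dess–Martin periodinane, CH2Cl2, rt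
Reagents that add atoms: none
Why: Dess–Martin oxidation gives the C8 aldehyde without touching the olefin or the benzylic ethers.

**Step 12**
Reactants: 21
Product: 22 2-[(1R,3R,4S)-3-{(3R,4S)-4,5-bis[(4-methoxybenzyl)oxy]-3-methylpentyl}-4-hydroxy-2-methylidenecyclohexyl]-N-methoxy-N,2-dimethylpropanamide
Conditions: Me2AlCl (2.5 equiv), CH2Cl2, −78 to −20 °C
Reagents that add atoms: none
Why: Type-2 intramolecular carbonyl-ene reaction, in which the activated C8 aldehyde bonds to C9 of the trisubstituted olefin while a C20 hydrogen shifts to oxygen to leave the exocyclic C10=CH2; a chair with the C5 arm equatorial and the E olefin should place the C9 chain equatorial, cis to the C5 arm, and the bridged closed transition state the C8 hydroxyl axial.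

**Step 13**
Reactants: 22
Product: 23 4-[(1R,3R,4S)-3-{(3R,4S)-4,5-bis[(4-methoxybenzyl)oxy]-3-methylpentyl}-4-hydroxy-2-methylidenecyclohexyl]-4-methylpent-1-en-3-one
Conditions: CH2=CHMgBr (3.5 equiv), THF, −20 to 0 °C; cold 1 M HCl quench
Reagents that add atoms: vinylmagnesium bromide, C=C[Mg]Br
Why: Weinreb ketone synthesis, in which the chelated tetrahedral adduct prevents over-addition and gives the C3 vinyl ketone (C1=C2) after one equivalent of reagent is spent on the C8 hydroxyl.

**Step 14**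
Reactants: 23
Product: 24 (5R,8S,9R,10S,13R,14S)-8-hydroxy-14,15-bis[(4-methoxybenzyl)oxy]-17-norlabdan-3-one
Conditions: Fe(acac)3 (0.3 equiv), PhSiH3 (2.5 equiv), EtOH/ethylene glycol 5:1, 60 °C
Reagents that add atoms: none
Why: An iron hydride formed from Fe(acac)3 and PhSiH3 transfers a hydrogen atom to the terminal carbon of the electron-rich C10=CH2 olefin, which creates the C20 methyl and a tertiary radical at C10; this nucleophilic radical adds to C1 of the vinyl ketone, and the C2 α-keto radical is reduced by divalent iron and protonated by ethanol. The closest known reaction type is the metal-hydride hydrogen-atom-transfer reductive olefin–enone coupling, here intramolecular (a Giese-type radical conjugate addition). Ring A closes 6-endo-trig, because attack at C1 gives the carbonyl-stabilized radical whereas 5-exo attack at C2 would give an unstabilized primary radical through a tether strained by the sp2 C3. The new quaternary stereocenter C10 is controlled by C5: in a chair-like transition state the C4 arm leaves C5 equatorially and C1 bonds equatorially to C10 while the new methyl turns axial, which should give the trans ring fusion (5α-H, 10β-CH3), as tertiary ring radicals do when they close onto a chain on the neighboring carbon in radical polyene cyclizations. The step needs hydrogen-atom transfer to the 1,1-disubstituted olefin and not to the electron-poor enone (secured by polarity), and closure faster than reduction of the tertiary radical (secured by the gem-dimethyl arm and the activated acceptor). The C3 carbonyl is the helper that is removed in step 15.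

**Step 15**
Reactants: 24
Product: 26 (5S,8S,9R,10S,13R,14S)-14,15-bis[(4-methoxybenzyl)oxy]-17-norlabdan-8-ol, via hydrazone 25 (not isolated)
Conditions: N2H4·H2O, KOH, diethylene glycol, 130 °C, then 200 °C
Reagents that add atoms: none
Why: Wolff–Kishner reduction (Huang-Minlon procedure), which is reliable for 4,4-dimethyl-3-ketones of this ring type and leaves the ethers and the secondary alcohol untouched.

**Step 16**
Reactants: 26
Product: 27 (5S,9R,10S,13R,14S)-14,15-bis[(4-methoxybenzyl)oxy]-17-norlabdan-8-one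
Conditions: Dess–Martin periodinane, CH2Cl2, rt
Reagents that add atoms: none
Why: Dess–Martin oxidation removes the temporary C8 stereocenter, and C9, now α to the ketone, already holds the thermodynamically preferred equatorial side chain.

**Step 17**
Reactants: 27
Product: 28 (5S,9S,10S,13R,14S)-14,15-bis[(4-methoxybenzyl)oxy]labd-8(17)-ene
Conditions: Ph3PCH3Br, KOtBu, toluene, 90 °C
Reagents that add atoms: methyltriphenylphosphonium bromide, C[P+](c1ccccc1)(c1ccccc1)c1ccccc1.[Br-]
Why: Wittig methylenation of the hindered 8-ketone installs C17, and any enolization at C9 under the basic conditions returns the equatorial, natural configuration.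

**Step 18**
Reactants: 28
Product: 29 (5S,9S,10S,13R,14S)-labd-8(17)-ene-14,15-diol
Conditions: DDQ (2.5 equiv), CH2Cl2/aqueous pH 7 buffer, 0 °C to rt
Reagents that add atoms: none
Why: Oxidative cleavage of both PMB ethers by hydride abstraction at the electron-rich benzylic positions leaves the isolated exocyclic olefin alone.

**Step 19**
Reactants: 29
Product: 30 (5S,9S,10S,13R,14S)-14-hydroxylabd-8(17)-en-15-yl acetate
Conditions: AcCl (1.05 equiv), 2,4,6-collidine, CH2Cl2, −78 °C
Reagents that add atoms: acetyl chloride, CC(Cl)=O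
Why: Kinetically selective acylation of the primary over the secondary hydroxyl of the 1,2-diol at low temperature with a hindered base.

**Compound list**
1 | 2-[(4-methoxybenzyl)oxy]acetaldehyde | O=CCOCc1ccc(OC)cc1 | starting material
2 | (Z)-but-2-ene | C/C=C\C | starting material
3 | (Z)-crotylbis(isopinocampheyl)borane | C/C=C\CB([C@@H]1C[C@@H]2C[C@H]([C@H]1C)C2(C)C)[C@@H]1C[C@@H]2C[C@H]([C@H]1C)C2(C)C | intermediate (not isolated)
4 | O-bis(isopinocampheyl)boryl ether of 5 | C=C[C@@H](C)[C@H](OB([C@@H]1C[C@@H]2C[C@H]([C@H]1C)C2(C)C)[C@@H]1C[C@@H]2C[C@H]([C@H]1C)C2(C)C)COCc1ccc(OC)cc1 | intermediate (not isolated)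
5 | (2S,3R)-1-[(4-methoxybenzyl)oxy]-3-methylpent-4-en-2-ol | C=C[C@@H](C)[C@H](O)COCc1ccc(OC)cc1 | intermediate
6 | (2S,3R)-1,2-bis[(4-methoxybenzyl)oxy]-3-methylpent-4-ene | C=C[C@@H](C)[C@H](OCc1ccc(OC)cc1)COCc1ccc(OC)cc1 | intermediate
7 | hex-4-yn-1-ol | CC#CCCCO | starting material
8 | tert-butyl(hex-4-yn-1-yloxy)dimethylsilane | CC#CCCCO[Si](C)(C)C(C)(C)C | intermediate
9 | (E)-[6-(tert-butyldimethylsilyloxy)hex-2-en-2-yl]zirconocene chloride | C/C(=C\CCCO[Si](C)(C)C(C)(C)C)[Zr](Cl)(C1C=CC=C1)C1C=CC=C1 | intermediate (not isolated)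
10 | (E)-tert-butyl[(5-iodohex-4-en-1-yl)oxy]dimethylsilane | C/C(I)=C\CCCO[Si](C)(C)C(C)(C)C | intermediate
11 | 9-{(3R,4S)-4,5-bis[(4-methoxybenzyl)oxy]-3-methylpentyl}-9-borabicyclo[3.3.1]nonane | B1(CC[C@@H](C)[C@H](OCc2ccc(OC)cc2)COCc2ccc(OC)cc2)C2CCCC1CCC2 | intermediate (not isolated)
12 | (4E,9R,10S)-1-[(tert-butyldimethylsilyl)oxy]-10,11-bis[(4-methoxybenzyl)oxy]-5,9-dimethylundec-4-en-6-one | C/C(=C\CCCO[Si](C)(C)C(C)(C)C)C(=O)CC[C@@H](C)[C@H](OCc1ccc(OC)cc1)COCc1ccc(OC)cc1 | intermediate
13 | (4E,6S,9R,10S)-1-[(tert-butyldimethylsilyl)oxy]-10,11-bis[(4-methoxybenzyl)oxy]-5,9-dimethylundec-4-en-6-ol | C/C(=C\CCCO[Si](C)(C)C(C)(C)C)[C@@H](O)CC[C@@H](C)[C@H](OCc1ccc(OC)cc1)COCc1ccc(OC)cc1 | intermediate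
14 | 2-methylpropanoate of 13 | C/C(=C\CCCO[Si](C)(C)C(C)(C)C)[C@@H](OC(=O)C(C)C)CC[C@@H](C)[C@H](OCc1ccc(OC)cc1)COCc1ccc(OC)cc1 | intermediate
15 | O-trimethylsilyl ketene acetal of 14 | C/C(=C\CCCO[Si](C)(C)C(C)(C)C)[C@@H](OC(O[Si](C)(C)C)=C(C)C)CC[C@@H](C)[C@H](OCc1ccc(OC)cc1)COCc1ccc(OC)cc1 | intermediate (not isolated)
16 | trimethylsilyl ester of 17 | C[Si](C)(C)OC(=O)C(C)(C)[C@H](CCCO[Si](C)(C)C(C)(C)C)/C(C)=C/CC[C@@H](C)[C@H](OCc1ccc(OC)cc1)COCc1ccc(OC)cc1 | intermediate (not isolated)
17 | (3R,4E,8R,9S)-3-{3-[(tert-butyldimethylsilyl)oxy]propyl}-9,10-bis[(4-methoxybenzyl)oxy]-2,2,4,8-tetramethyldec-4-enoic acid | OC(=O)C(C)(C)[C@H](CCCO[Si](C)(C)C(C)(C)C)/C(C)=C/CC[C@@H](C)[C@H](OCc1ccc(OC)cc1)COCc1ccc(OC)cc1 | intermediate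
18 | acid chloride of 17 | ClC(=O)C(C)(C)[C@H](CCCO[Si](C)(C)C(C)(C)C)/C(C)=C/CC[C@@H](C)[C@H](OCc1ccc(OC)cc1)COCc1ccc(OC)cc1 | intermediate (not isolated)
19 | (3R,4E,8R,9S)-3-{3-[(tert-butyldimethylsilyl)oxy]propyl}-N-methoxy-9,10-bis[(4-methoxybenzyl)oxy]-N,2,2,4,8-pentamethyldec-4-enamide | CON(C)C(=O)C(C)(C)[C@H](CCCO[Si](C)(C)C(C)(C)C)/C(C)=C/CC[C@@H](C)[C@H](OCc1ccc(OC)cc1)COCc1ccc(OC)cc1 | intermediate
20 | (3R,4E,8R,9S)-3-(3-hydroxypropyl)-N-methoxy-9,10-bis[(4-methoxybenzyl)oxy]-N,2,2,4,8-pentamethyldec-4-enamide | CON(C)C(=O)C(C)(C)[C@H](CCCO)/C(C)=C/CC[C@@H](C)[C@H](OCc1ccc(OC)cc1)COCc1ccc(OC)cc1 | intermediate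
21 | (3R,4E,8R,9S)-N-methoxy-9,10-bis[(4-methoxybenzyl)oxy]-N,2,2,4,8-pentamethyl-3-(3-oxopropyl)dec-4-enamide | CON(C)C(=O)C(C)(C)[C@H](CCC=O)/C(C)=C/CC[C@@H](C)[C@H](OCc1ccc(OC)cc1)COCc1ccc(OC)cc1 | intermediate
22 | 2-[(1R,3R,4S)-3-{(3R,4S)-4,5-bis[(4-methoxybenzyl)oxy]-3-methylpentyl}-4-hydroxy-2-methylidenecyclohexyl]-N-methoxy-N,2-dimethylpropanamide | C=C1[C@H](C(C)(C)C(=O)N(C)OC)CC[C@H](O)[C@@H]1CC[C@@H](C)[C@H](OCc1ccc(OC)cc1)COCc1ccc(OC)cc1 | intermediate
23 | 4-[(1R,3R,4S)-3-{(3R,4S)-4,5-bis[(4-methoxybenzyl)oxy]-3-methylpentyl}-4-hydroxy-2-methylidenecyclohexyl]-4-methylpent-1-en-3-one | C=C1[C@H](C(C)(C)C(=O)C=C)CC[C@H](O)[C@@H]1CC[C@@H](C)[C@H](OCc1ccc(OC)cc1)COCc1ccc(OC)cc1 | intermediate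
24 | (5R,8S,9R,10S,13R,14S)-8-hydroxy-14,15-bis[(4-methoxybenzyl)oxy]-17-norlabdan-3-one (trans-decalin, 5α-H, 10β-CH3, 9β side chain, 8β-OH) | O[C@H]1CC[C@H]2C(C)(C)C(=O)CC[C@]2(C)[C@H]1CC[C@@H](C)[C@H](OCc1ccc(OC)cc1)COCc1ccc(OC)cc1 | intermediate
25 | hydrazone of 24 | O[C@H]1CC[C@H]2C(C)(C)C(=NN)CC[C@]2(C)[C@H]1CC[C@@H](C)[C@H](OCc1ccc(OC)cc1)COCc1ccc(OC)cc1 | intermediate (not isolated)
26 | (5S,8S,9R,10S,13R,14S)-14,15-bis[(4-methoxybenzyl)oxy]-17-norlabdan-8-ol | O[C@H]1CC[C@H]2C(C)(C)CCC[C@]2(C)[C@H]1CC[C@@H](C)[C@H](OCc1ccc(OC)cc1)COCc1ccc(OC)cc1 | intermediate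
27 | (5S,9R,10S,13R,14S)-14,15-bis[(4-methoxybenzyl)oxy]-17-norlabdan-8-one | O=C1CC[C@H]2C(C)(C)CCC[C@]2(C)[C@H]1CC[C@@H](C)[C@H](OCc1ccc(OC)cc1)COCc1ccc(OC)cc1 | intermediate
28 | (5S,9S,10S,13R,14S)-14,15-bis[(4-methoxybenzyl)oxy]labd-8(17)-ene | C=C1CC[C@H]2C(C)(C)CCC[C@]2(C)[C@H]1CC[C@@H](C)[C@H](OCc1ccc(OC)cc1)COCc1ccc(OC)cc1 | intermediate
29 | (5S,9S,10S,13R,14S)-labd-8(17)-ene-14,15-diol | C=C1CC[C@H]2C(C)(C)CCC[C@]2(C)[C@H]1CC[C@@H](C)[C@H](O)CO | intermediate
30 | (5S,9S,10S,13R,14S)-14-hydroxylabd-8(17)-en-15-yl acetate | C=C1CC[C@H]2C(C)(C)CCC[C@]2(C)[C@H]1CC[C@@H](C)[C@H](O)COC(C)=O | target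

**Step count**
Total: 19 steps. Longest linear sequence: 17 steps (steps 1, 2 and 5–19 from 1; equally steps 3–19 from 7).

**Steps most likely to fail, with fallbacks**

Step 14. The iron hydride may reduce the tertiary C10 radical or the enone before ring closure, or reversible hydrogen-atom transfer may move the olefin into the ring. The fallback makes the same radical by halogen abstraction under low hydride concentration. It sets out from 22: HCl in CH2Cl2 at −78 °C should add in the Markovnikov sense to C10=CH2 and give 2-[(1S,3S,4S)-2-chloro-3-{(3R,4S)-4,5-bis[(4-methoxybenzyl)oxy]-3-methylpentyl}-4-hydroxy-2-methylcyclohexyl]-N-methoxy-N,2-dimethylpropanamide F5 (C10 epimers, both usable). CH2=CHMgBr then gives the corresponding chloro vinyl ketone F6. Slow addition of Bu3SnH with AIBN in benzene at 80 °C abstracts chlorine, and the same 6-endo closure returns to the route at 24.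

Step 12. The closure may become stepwise and cationic, with proton loss toward C5 (endocyclic olefin) or capture of the C10 cation by chloride or by the amide oxygen instead of the concerted hydrogen shift. The fallback replaces the ene reaction by an intramolecular Nozaki–Hiyama allylation and sets out from 21. SeO2 (cat.) with t-BuOOH should hydroxylate the C20 methyl, the allylic position at the more substituted olefin end, to give the 4-(hydroxymethyl) analogue of 21 F3. CBr4/PPh3 converts it into the 4-(bromomethyl) analogue of 21 F4. CrCl2 in THF forms the allylchromium, which adds through its γ-carbon C9 to the C8 aldehyde and shifts the olefin to C10=C20. Its closed six-membered arrangement Cr–O–C8–C9–C10–C20 spans the same atoms as the ene transition state, so the same isomer is expected and the fallback returns to the route at 22.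

Step 5. Transmetalation may outrun CO insertion (direct B-alkyl coupling to a diene-free alkyl-alkenyl product), or the alkylpalladium may lose a β-hydride. The fallback builds the enone by hydroformylation and carbonyl addition and sets out from 6. Rh(acac)(CO)2/Xantphos under CO/H2 should give the linear aldehyde (4R,5S)-5,6-bis[(4-methoxybenzyl)oxy]-4-methylhexanal F1. The alkenyllithium made from 10 with t-BuLi at −78 °C adds to it and gives (4E,9R,10S)-1-[(tert-butyldimethylsilyl)oxy]-10,11-bis[(4-methoxybenzyl)oxy]-5,9-dimethylundec-4-en-6-ol as a C6 epimer mixture F2. Dess–Martin oxidation returns to the route at 12.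

**Further compounds**
F1 | step 5 | (4R,5S)-5,6-bis[(4-methoxybenzyl)oxy]-4-methylhexanal | O=CCC[C@@H](C)[C@H](OCc1ccc(OC)cc1)COCc1ccc(OC)cc1
F2 | step 5 | (4E,9R,10S)-1-[(tert-butyldimethylsilyl)oxy]-10,11-bis[(4-methoxybenzyl)oxy]-5,9-dimethylundec-4-en-6-ol (C6 epimer mixture) | C/C(=C\CCCO[Si](C)(C)C(C)(C)C)C(O)CC[C@@H](C)[C@H](OCc1ccc(OC)cc1)COCc1ccc(OC)cc1
F3 | step 12 | 4-(hydroxymethyl) analogue of 21 (C20 alcohol) | CON(C)C(=O)C(C)(C)[C@H](CCC=O)/C(CO)=C/CC[C@@H](C)[C@H](OCc1ccc(OC)cc1)COCc1ccc(OC)cc1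
F4 | step 12 | 4-(bromomethyl) analogue of 21 (C20 bromide) | CON(C)C(=O)C(C)(C)[C@H](CCC=O)/C(CBr)=C/CC[C@@H](C)[C@H](OCc1ccc(OC)cc1)COCc1ccc(OC)cc1
F5 | step 14 | 2-[(1S,3S,4S)-2-chloro-3-{(3R,4S)-4,5-bis[(4-methoxybenzyl)oxy]-3-methylpentyl}-4-hydroxy-2-methylcyclohexyl]-N-methoxy-N,2-dimethylpropanamide | CC1(Cl)[C@H](C(C)(C)C(=O)N(C)OC)CC[C@H](O)[C@@H]1CC[C@@H](C)[C@H](OCc1ccc(OC)cc1)COCc1ccc(OC)cc1
F6 | step 14 | 4-[(1S,3S,4S)-2-chloro-3-{(3R,4S)-4,5-bis[(4-methoxybenzyl)oxy]-3-methylpentyl}-4-hydroxy-2-methylcyclohexyl]-4-methylpent-1-en-3-one | CC1(Cl)[C@H](C(C)(C)C(=O)C=C)CC[C@H](O)[C@@H]1CC[C@@H](C)[C@H](OCc1ccc(OC)cc1)COCc1ccc(OC)cc1
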